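I dose the E. That is my decision for the next run, and the argument for it follows.

| flask | E | Z | remark | time |
|---|---|---|---|---|
| red | 10 mM | 0.23 mol% | run made earlier |  |
| teal | 10 mM | 0.32 mol% | run made earlier |  |
| ochre | 10 mM | 0.51 mol% | run made earlier |  |
| Saturday's | 10 mM | 0.23 mol% | one stirred flow tank at steady state, fed with the mixture as stated, mean residence time 4.0 min |  |
| Sunday's | 10 mM | 0.23 mol% | plug flow through a tube for 4.0 min, no back-mixing | 4.0 min |
| Monday's | 10 mM (fed, over 3.20 min) | 0.23 mol% | a stirred flask in which E is dosed at a steady rate over 3.20 min without added volume, worked up at 4.0 min | 4.0 min |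
| Wednesday's | 10 mM | 0.23 mol% | everything together in a closed stirred flask, run for 4.0 min | 4.0 min |

| run | time / min | X / % |
|---|---|---|
| red | 0.167 | 14.4 |
| red | 0.333 | 24.0 |
| red | 0.667 | 39.7 |
| red | 1.00 | 47.0 |
| red | 1.33 | 50.6 |
| red | 2.00 | 49.4 |
| red | 2.50 | 46.9 |
| teal | 0.200 | 17.2 |
| teal | 0.667 | 38.1 |
| teal | 1.00 | 45.4 |
| teal | 1.50 | 46.6 |
| teal | 2.50 | 42.0 |
| teal | 3.00 | 39.3 |
| teal | 4.00 | 30.9 |
| ochre | 0.500 | 31.7 |
| ochre | 1.00 | 38.7 |
| ochre | 1.50 | 38.7 |
| ochre | 2.50 | 32.1 |
| ochre | 3.00 | 28.9 |
| ochre | 4.00 | 22.0 |

(standard deviation of a reading: 1 percentage point)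

- the stated concentrations are those of everything mixed, before any reaction; amounts are the same in each set-up
- steps thought possible: X + Z <-> Q + Z; Z + X -> Z + L; E <-> X
- the feed brings no volume worth counting
- the earlier runs were made in a closed, stirred flask

- the set-up with the highest amount of X at the outlet or at the end, in percent of the E put in ("none" if the first two lie within 2 percentage points) (Saturday's / Sunday's / Monday's / Wednesday's / none)
- amount of X at the outlet or at the end, in percent of the E put in, Saturday's
- amount of X at the outlet or at the end, in percent of the E put in, Sunday's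
- amount of X at the outlet or at the end, in percent of the E put in, Monday's
- amount of X at the outlet or at the end, in percent of the E put in, Wednesday's

In the red run X reads 50.6% of the charge at 1.33 min and has come down to 46.9% at 2.50 min. The teal run, with Z at 0.32 mol% against 0.23 mol%, goes on down from 42.0% at 2.50 min to 30.9% at 4.00 min, so in the teal run the late readings fall as time goes on. I take each step as pseudo-first-order at fixed Z, which makes a dosed flask a mixture of batch runs of different ages.

I carry the reading time minus the midpoint of the feed, 2.40 min for Monday's, and call it the mean age of the charge. In Sunday's and Wednesday's the mean age is 4.0 min, longer than in Monday's and later than the last red reading, so I charge Monday's dosing. My own figure for Monday's is the nearest red reading, 46.9%, taken at 2.50 min, a little later than the mean age.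

The forecast, holding that “each E portion has an age between 0.8 and 4 min”, names Monday's and sets Monday's at 46%, a little below my figure. It gives 33.5% for Saturday's, 38.5% for Sunday's and 38.5% for Wednesday's.

The flasks give 34.9% for Saturday's, 38.6% for Sunday's, 46.2% for Monday's and 38.6% for Wednesday's, so Monday's is highest.

    X + Z ⇌ Q + Z, rate k1*[Z]*[X] forward; the back reaction follows from the equilibrium constant (K = 3.00, k = 6320 L mol⁻¹ min⁻¹)
    Z + X → Z + L (k = 5270 L mol⁻¹ min⁻¹)
    E ⇌ X (K = 2.56, k = 0.982 min⁻¹)

In Monday's the mean age of 2.40 min is longer than the 0.71 min half-life of E by its forward step and shorter than the 5.7 min half-life of X on the path to L, and at the end X stands at 46.2% with L at 11.8%. In the neighbouring flask, Monday's left until 15 min, the mean age is 13.4 min, longer than that half-life, and X has dropped to 12.4% while L holds the most at 45.2%.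

The earlier runs and the new flask are simulated with made-up constants, and the scatter is random.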